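Time works against the target in the earlier runs after a short early rise, so we reckon the two ends apart and then join them.

| setting | oak | elm | maple | flask |
|---|---|---|---|---|
| substrate | 0.0020 M | 0.0020 M | 0.0040 M | 0.0020 M |
| reagent | 5 mM | 20 mM | 10 mM | 10.0 mM |
| remark | run made earlier | run made earlier | run made earlier |  |
| time |  |  |  | 4.0 h |

| run | time / h | target / % | substrate / % |
|---|---|---|---|
| oak | 0.0250 | 32.5 | 26.9 |
| oak | 0.133 | 63.7 | 3.3 |
| oak | 0.500 | 59.8 | 3.1 |
| oak | 2.50 | 31.2 | 2.1 |
| elm | 0.0250 | 63.3 | 2.7 |
| elm | 0.133 | 81.0 | 0.4 |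
| elm | 0.500 | 79.7 | 0.5 |
| elm | 2.50 | 74.0 | 0.1 |
| maple | 0.0250 | 46.8 | 9.7 |
| maple | 0.133 | 68.5 | 1.3 |
| maple | 0.500 | 68.0 | 0.8 |
| maple | 2.50 | 60.6 | 1.2 |

(standard deviation of a reading: 0.5 percentage points)

- a reading or a percentage of target counts all its forms, free or not

- time, not beyond 4.0 h, at which the flask holds most target
- the amount of target, in percent of the substrate charged, at that time

At the late end, between 0.500 h and 2.50 h, the oak run loses 0.143 h⁻¹ of its charge and the elm run 0.0285 h⁻¹, both at the flask's substrate charge. In oak and elm substrate is the limiting reagent, and we multiply each loss by the excess of reagent over substrate as charged, which gives 0.429 mM h⁻¹ and 0.513 mM h⁻¹. Their mean is our rule of thumb, the drain 0.471 mM h⁻¹: at this substrate charge, the late loss per hour is the drain divided by the excess. For the flask that means 0.0589 h⁻¹.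

The rule has borders. Maple, with twice the substrate, gives 0.222 mM h⁻¹, about half the drain, so we use the drain at the substrate charge of oak and elm and not at maple's. Early on, oak gains 2.89 h⁻¹, which is 20.2 times its late loss, so we do not use the rule during the rise. Oak, elm and maple each read higher at 0.133 h than at 0.500 h, so we put the flask's top near 0.133 h. The flask's reagent lies midway between oak and elm by ratio, so we take the geometric mean of their readings at that time as our height, 71.8%.

The forecast says 0.2 h (0.1 h to 0.4 h) and 73% (69% to 77%), holding that “reagent seems to protect the target”. Our time and our height are both lower than its values.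

The flask tops out at 0.115 h with 74.6%, earlier than the forecast's time, and 70.6% of the charge then stands as crystals, counted within that target.

substrate + intermediate → side product (k = 3.60 L mol⁻¹ s⁻¹); crystals ⇌ target, rate k2*(cs2 - [target]) while solid is left; crystals form when [target] > cs2 (solubility = 0.0810 mM, k = 0.910 s⁻¹); substrate + reagent ⇌ intermediate (K = 810 L mol⁻¹, k = 3.70 L mol⁻¹ s⁻¹); intermediate ⇌ target (K = 0.440, k = 0.0230 s⁻¹) From that top the drain's 0.0589 h⁻¹ leaves 51.7% at 4.0 h, and the flask holds 50.4%. The neighbour charged with 0.0060 M of reagent tops out at 67.6%. The drain gives it 0.118 h⁻¹, so 20.4% after 4.0 h, and it holds 24.4%.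

All runs come from a simulation with made-up constants.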